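**Strategy.** The flavonol is cut at C3–C4 of the pyranone ring (ring C). In the chromane-3,4-dione tautomer these two neighbouring ring carbons are both carbonyl carbons, so they can only be joined after the polarity of one is inverted. A carbene catalyst turns the A-ring aldehyde carbon (C4) into an acyl anion that acylates an activated ester carbon (C3). That single operation forms C3–C4, closes ring C and, after enolisation, exposes the 3-hydroxyl that is later sulfated. The precursor 9 is a racemic trifluoroethyl α-aryl-α-aryloxyacetate in which C2 already carries the B ring and O1 of a 2-formylphenol; 5-OH and 3′-OH are benzyl ethers.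

Key step: step 7

Remark: the target has no stereogenic element, so nothing has to be set; the one sp3 stereocentre on the way (the ArCH(OAr) carbon of 8, 9 and 10, later C2) is carried as the racemate and disappears on aromatisation.
Remark: the target is taken as the free hydrogen sulfate as drawn; it is kept as its triethylammonium salt until the final ion exchange, and the free acid should be handled cold.

**Route**

Step 1
Reactants: 1 2,4,6-trihydroxybenzaldehyde
Product: 2 2,6-dihydroxy-4-methoxybenzaldehyde
Conditions: Me2SO4 (1.0 equiv), K2CO3 (1.0 equiv), acetone, 0 °C → rt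
Reagents that add atoms: dimethyl sulfate, COS(=O)(=O)OC
Why: Williamson O-methylation with base as the limiting reagent; the 4-OH is para to the formyl group and outside its hydrogen-bond chelate, so it is the most acidic and most accessible hydroxyl and should be methylated in preference to the 2- and 6-OH.

Step 2
Reactants: 2 2,6-dihydroxy-4-methoxybenzaldehyde
Product: 3 2-benzyloxy-6-hydroxy-4-methoxybenzaldehyde
Conditions: BnBr (1.0 equiv), K2CO3 (1.0 equiv), DMF, rt
Reagents that add atoms: benzyl bromide, BrCc1ccccc1
Why: Williamson benzylation of one of two equivalent ortho-hydroxyls; once the first is etherified the remaining OH is locked in the chelate with the aldehyde and reacts far more slowly, so one equivalent of bromide should stop at the mono-ether.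

Step 3
Reactants: 4 3-hydroxy-4-methoxyphenylacetic acid
Product: 5 3-benzyloxy-4-methoxyphenylacetic acid
Conditions: BnBr (1.2 equiv), NaOH (2.5 equiv), EtOH/H2O, reflux; then aq. HCl to pH 2
Reagents that add atoms: benzyl bromide, BrCc1ccccc1
Why: Williamson etherification in aqueous-alcoholic hydroxide; the phenoxide is much more nucleophilic than the carboxylate, and any benzyl ester that forms is saponified in the same pot.

Step 4
Reactants: 5 3-benzyloxy-4-methoxyphenylacetic acid; 6 2,2,2-trifluoroethanol
Product: 7 2,2,2-trifluoroethyl 2-(3-benzyloxy-4-methoxyphenyl)acetate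
Conditions: DCC (1.1 equiv), DMAP (10 mol%), CH2Cl2, 0 °C → rt
Reagents that add atoms: none
Why: Steglich esterification; the DMAP-derived acylpyridinium is reactive enough to be trapped by the weakly nucleophilic trifluoroethanol.

Step 5
Reactants: 7 2,2,2-trifluoroethyl 2-(3-benzyloxy-4-methoxyphenyl)acetate
Product: 8 2,2,2-trifluoroethyl 2-bromo-2-(3-benzyloxy-4-methoxyphenyl)acetate (racemic)
Conditions: NBS (1.05 equiv), AIBN (5 mol%), PhCF3, 80 °C
Reagents that add atoms: N-bromosuccinimide, O=C1CCC(=O)N1Br
Why: Wohl–Ziegler radical bromination; the C–H flanked by the aryl ring and the ester gives a captodatively stabilised radical, the low bromine concentration in a non-polar solvent should hold back electrophilic ring bromination, and aryl benzyl ethers normally tolerate these conditions; the new stereocentre is formed as the racemate.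

Step 6
Reactants: 3 2-benzyloxy-6-hydroxy-4-methoxybenzaldehyde; 8 2,2,2-trifluoroethyl 2-bromo-2-(3-benzyloxy-4-methoxyphenyl)acetate (racemic)
Product: 9 2,2,2-trifluoroethyl 2-(3-benzyloxy-2-formyl-5-methoxyphenoxy)-2-(3-benzyloxy-4-methoxyphenyl)acetate (racemic)
Conditions: K2CO3 (1.2 equiv), MeCN, 0 °C → rt
Reagents that add atoms: none
Why: Williamson ether synthesis by SN2 displacement; the secondary benzylic α-bromo ester is a strongly activated electrophile, so the chelated phenoxide of 3 should alkylate near room temperature with carbonate only, which is mild enough to spare the trifluoroethyl ester and the acidic α-H of the product (racemic, no stereocontrol needed).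

Step 7
Reactants: 9 2,2,2-trifluoroethyl 2-(3-benzyloxy-2-formyl-5-methoxyphenoxy)-2-(3-benzyloxy-4-methoxyphenyl)acetate (racemic)
Product: 11 5-benzyloxy-2-(3-benzyloxy-4-methoxyphenyl)-3-hydroxy-7-methoxychromen-4-one, via chromane-3,4-dione 10 (not isolated)
Conditions: 3,4,5-trimethylthiazolium iodide (20 mol%), DBU (15 mol%), 4 Å MS, degassed THF (0.02 M), Ar, rt → 60 °C
Reagents that add atoms: none
Why: Proposed new method: the thiazolylidene adds to the aldehyde carbon of 9 and proton transfer gives the Breslow enaminol, which makes that carbon (future C4) nucleophilic; it attacks the trifluoroethyl ester carbonyl (future C3) in a 6-exo-trig closure of the pyranone ring, the tetrahedral adduct ejects trifluoroethoxide, and release of the carbene leaves chromane-3,4-dione 10. The closest known reaction types are the carbene-catalysed intramolecular crossed benzoin of 2-(2-oxoalkoxy)benzaldehydes, which gives 3-hydroxychroman-4-ones, and the related aldehyde–nitrile coupling that gives 3-aminochromones; here the acceptor is an ester, and the good trifluoroethoxide leaving group is what should make the addition productive instead of reverting. Enolisation of 10 through its C2–H gives the aromatic, internally hydrogen-bonded 3-hydroxy-4-pyranone 11, which should make the sequence irreversible and removes the only stereocentre, so no stereocontrol is required. The selectivity needed is chemoselectivity for C-acylation of the acyl anion over base-induced aldol closure of the ester enolate onto the aldehyde, over intermolecular benzoin and over direct attack of the carbene on the ester; it should be secured by a small carbene with one open flank for the di-ortho-substituted aldehyde, by keeping the base below the azolium loading, by an ester that is activated but not an aryl ester, by high dilution, by the two ortho-alkoxy groups that block aldehyde–aldehyde coupling, and by the fact that the aldol adduct has a quaternary carbon, cannot dehydrate and should revert.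

Step 8
Reactants: 11 5-benzyloxy-2-(3-benzyloxy-4-methoxyphenyl)-3-hydroxy-7-methoxychromen-4-one
Product: 12 triethylammonium 5-benzyloxy-2-(3-benzyloxy-4-methoxyphenyl)-7-methoxy-4-oxochromen-3-yl sulfate
Conditions: SO3·NEt3 (5 equiv), Et3N (2 equiv), DMF, 60 °C; silica (CH2Cl2/MeOH, 1% Et3N)
Reagents that add atoms: sulfur trioxide–triethylamine complex, CC[N+](CC)(CC)S(=O)(=O)[O-]
Why: O-sulfation with a sulfur trioxide–amine complex; the enolic 3-OH is the only free hydroxyl, so the sulfate monoester should form there and be isolated as its triethylammonium salt.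

Step 9
Reactants: 12 triethylammonium 5-benzyloxy-2-(3-benzyloxy-4-methoxyphenyl)-7-methoxy-4-oxochromen-3-yl sulfate
Product: 14 ombuin 3-O-sulfate (5-hydroxy-2-(3-hydroxy-4-methoxyphenyl)-7-methoxy-4-oxochromen-3-yl hydrogen sulfate), via triethylammonium ombuin 3-O-sulfate 13 (not isolated)
Conditions: H2 (1 atm), 10% Pd/C, MeOH/THF, rt; filter; Dowex 50WX8 (H+ form), MeOH/H2O, 0 °C; lyophilise
Reagents that add atoms: none
Why: Catalytic hydrogenolysis of the two aryl benzyl ethers, under which the sulfate monoester salt and the chromone C2=C3 bond should stay intact at 1 atm, followed by cation exchange that replaces triethylammonium by a proton.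

**Compound list**

1 | 2,4,6-trihydroxybenzaldehyde | O=Cc1c(O)cc(O)cc1O | starting material
2 | 2,6-dihydroxy-4-methoxybenzaldehyde | COc1cc(O)c(C=O)c(O)c1 | intermediate
3 | 2-benzyloxy-6-hydroxy-4-methoxybenzaldehyde | COc1cc(O)c(C=O)c(OCc2ccccc2)c1 | intermediate
4 | 3-hydroxy-4-methoxyphenylacetic acid | COc1ccc(CC(=O)O)cc1O | starting material
5 | 3-benzyloxy-4-methoxyphenylacetic acid | COc1ccc(CC(=O)O)cc1OCc1ccccc1 | intermediate
6 | 2,2,2-trifluoroethanol | OCC(F)(F)F | starting material
7 | 2,2,2-trifluoroethyl 2-(3-benzyloxy-4-methoxyphenyl)acetate | COc1ccc(CC(=O)OCC(F)(F)F)cc1OCc1ccccc1 | intermediate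
8 | 2,2,2-trifluoroethyl 2-bromo-2-(3-benzyloxy-4-methoxyphenyl)acetate (racemic) | COc1ccc(C(Br)C(=O)OCC(F)(F)F)cc1OCc1ccccc1 | intermediate
9 | 2,2,2-trifluoroethyl 2-(3-benzyloxy-2-formyl-5-methoxyphenoxy)-2-(3-benzyloxy-4-methoxyphenyl)acetate (racemic) | COc1cc(OCc2ccccc2)c(C=O)c(OC(C(=O)OCC(F)(F)F)c2ccc(OC)c(OCc3ccccc3)c2)c1 | intermediate
10 | 5-benzyloxy-2-(3-benzyloxy-4-methoxyphenyl)-7-methoxychromane-3,4-dione (racemic) | COc1cc(OCc2ccccc2)c2c(c1)OC(c1ccc(OC)c(OCc3ccccc3)c1)C(=O)C2=O | intermediate (not isolated)
11 | 5-benzyloxy-2-(3-benzyloxy-4-methoxyphenyl)-3-hydroxy-7-methoxychromen-4-one | COc1cc(OCc2ccccc2)c2c(=O)c(O)c(-c3ccc(OC)c(OCc4ccccc4)c3)oc2c1 | intermediate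
12 | triethylammonium 5-benzyloxy-2-(3-benzyloxy-4-methoxyphenyl)-7-methoxy-4-oxochromen-3-yl sulfate | COc1cc(OCc2ccccc2)c2c(=O)c(OS(=O)(=O)[O-])c(-c3ccc(OC)c(OCc4ccccc4)c3)oc2c1.CC[NH+](CC)CC | intermediate
13 | triethylammonium 5-hydroxy-2-(3-hydroxy-4-methoxyphenyl)-7-methoxy-4-oxochromen-3-yl sulfate | COc1cc(O)c2c(=O)c(OS(=O)(=O)[O-])c(-c3ccc(OC)c(O)c3)oc2c1.CC[NH+](CC)CC | intermediate (not isolated)
14 | ombuin 3-O-sulfate (achiral) | COc1cc(O)c2c(=O)c(OS(=O)(=O)O)c(-c3ccc(OC)c(O)c3)oc2c1 | target

**Step count**

Total steps: 9. Longest linear sequence: 7 steps (4 → 5 → 7 → 8 → 9 → 11 → 12 → 14).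

**Steps most likely to fail**

1. Step 7 (the proposed new method). The hindered, electron-rich 2,6-dialkoxybenzaldehyde may be slow to form the Breslow intermediate, and base-induced aldol closure of the ester enolate onto the aldehyde may then outrun acylation. The fallback uses the known Algar–Flynn–Oyamada sequence and sets out from 3. Addition of MeMgBr (THF, 0 °C) would give 1-(2-benzyloxy-6-hydroxy-4-methoxyphenyl)ethanol F1. Oxidation with MnO2 (CH2Cl2) would give 1-(2-benzyloxy-6-hydroxy-4-methoxyphenyl)ethanone F2. Claisen–Schmidt condensation with commercial 3-benzyloxy-4-methoxybenzaldehyde (KOH, EtOH) would give (E)-1-(2-benzyloxy-6-hydroxy-4-methoxyphenyl)-3-(3-benzyloxy-4-methoxyphenyl)prop-2-en-1-one F3. Oxidative cyclisation with alkaline H2O2 (NaOH, MeOH, 0 °C) would then return to the route at 11.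

2. Step 5. Electrophilic bromination of the electron-rich dialkoxyarene, or hydrogen abstraction at the benzyl ether CH2, may compete with abstraction of the α-C–H. The fallback sets out from 7. Regitz diazo transfer (p-ABSA, DBU, MeCN, 0 °C → rt) would give 2,2,2-trifluoroethyl 2-(3-benzyloxy-4-methoxyphenyl)-2-diazoacetate F4. HBr (33% in AcOH, CH2Cl2, −20 °C) would protonate the diazo carbon and deliver bromide with loss of nitrogen, returning to the route at 8.

3. Step 6. Under carbonate the product may react on, by enolisation and intramolecular aldol addition to the ortho-aldehyde or by cleavage of the activated ester. The fallback sets out from 8 and 3 and forms the same C–O bond without a carbonate base. Silver-assisted hydrolysis of 8 (Ag2CO3, acetone/H2O, rt) would give 2,2,2-trifluoroethyl 2-(3-benzyloxy-4-methoxyphenyl)-2-hydroxyacetate F5. Mitsunobu etherification of phenol 3 with F5 (PPh3, DIAD, THF, 0 °C) would return to the route at 9.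

**Further compounds**

F1 | step 7 | 1-(2-benzyloxy-6-hydroxy-4-methoxyphenyl)ethanol (racemic) | COc1cc(O)c(C(C)O)c(OCc2ccccc2)c1
F2 | step 7 | 1-(2-benzyloxy-6-hydroxy-4-methoxyphenyl)ethanone | COc1cc(O)c(C(C)=O)c(OCc2ccccc2)c1
F3 | step 7 | (E)-1-(2-benzyloxy-6-hydroxy-4-methoxyphenyl)-3-(3-benzyloxy-4-methoxyphenyl)prop-2-en-1-one | COc1cc(O)c(C(=O)/C=C/c2ccc(OC)c(OCc3ccccc3)c2)c(OCc2ccccc2)c1
F4 | step 5 | 2,2,2-trifluoroethyl 2-(3-benzyloxy-4-methoxyphenyl)-2-diazoacetate | COc1ccc(C(=[N+]=[N-])C(=O)OCC(F)(F)F)cc1OCc1ccccc1
F5 | step 6 | 2,2,2-trifluoroethyl 2-(3-benzyloxy-4-methoxyphenyl)-2-hydroxyacetate (racemic) | COc1ccc(C(O)C(=O)OCC(F)(F)F)cc1OCc1ccccc1
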